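**Retrosynthetic overview**
1. Target 25 comes from enal 24 by conjugate reduction; the C8 formyl group is read as the retron of a C7=C8 allylic CH2O unit. The (13Z)-enoate side chain is carried intact from fragment 16.
2. Ring A is closed last, by ring-closing metathesis (C1=C2) between a vinyl group on C10 and the vinyl carbinol at C3, then saturated.
3. Ring B is formed first, in the key step: a silicon-tethered type 2 intramolecular Diels–Alder reaction of open-chain 18 joins C5 to C6 and C9 to C10 [(E)-α-methyl enal C1(=O)–C10=C5 plus diene C6=C7–C8=C9] and sets C5, C9 and C10.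
4. Enabling feature: the two oxygens of the target, the hydroxyl oxygen on C3 (ring A) and the formyl oxygen on C17 (the carbon on C8 of ring B), are joined as a temporary i-Pr2Si tether. It holds C4 and the C10 methyl endo, and the C3 stereocentre (from (S)-pantolactone) selects the enal face.
5. Fragments: dienal 5 (four steps from pantolactone) and dienol 16 (carbomagnesiation/iodination of propargyl alcohol, then Negishi coupling with the zinc reagent of (Z)-bromo enoate 11).

Key step: step 11

Assumption: labdane numbering is used throughout (ring A = C1–C5 and C10; ring B = C5–C10; C17 = formyl carbon on C8; C20 = methyl on C10; C11–C16 = side chain); the target has the ent-labdane configuration (3R,5S,8S,9R,10S), so C3 is taken from commercial (S)-pantolactone.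

Step 1
Reactants: 1 (S)-pantolactone
Product: 2 (3S)-4,4-dimethyloxolane-2,3-diol (lactol; both anomers)
Conditions: i-Bu2AlH (2.3 equiv), CH2Cl2, −78 °C; aq. potassium sodium tartrate
Reagents that add atoms: none
Why: Partial reduction of the γ-lactone by i-Bu2AlH stops at the aluminium lactolate at −78 °C (one extra equivalent is spent on the hydroxyl), and the carbinol stereocentre is not touched.

Step 2
Reactants: 2 (3S)-4,4-dimethyloxolane-2,3-diol
Product: 3 (3R)-2,2-dimethylpent-4-ene-1,3-diol
Conditions: Ph3PCH3Br (4.5 equiv), KOt-Bu (4.3 equiv), THF, 0 to 60 °C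
Reagents that add atoms: methyltriphenylphosphonium bromide, C[P+](c1ccccc1)(c1ccccc1)c1ccccc1.[Br-]
Why: Wittig methylenation of the open hydroxy-aldehyde form of the lactol with excess ylide (two equivalents act as base for the hydroxyls), as practised on unprotected sugar lactols; the carbinol centre keeps its configuration (the descriptor changes only through priorities).

Step 3
Reactants: 3 (3R)-2,2-dimethylpent-4-ene-1,3-diol
Product: 4 (3R)-3-hydroxy-2,2-dimethylpent-4-enal
Conditions: TEMPO (10 mol %), PhI(OAc)2 (1.1 equiv), CH2Cl2, 0 °C to rt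
Reagents that add atoms: none
Why: TEMPO/PhI(OAc)2 oxidation distinguishes the primary from the secondary hydroxyl on steric grounds and stops at the aldehyde, which has no α-hydrogen and so cannot epimerise or eliminate.

Step 4
Reactants: 4 (3R)-3-hydroxy-2,2-dimethylpent-4-enal
Product: 5 (2E,5R)-5-hydroxy-2,4,4-trimethylhepta-2,6-dienal
Conditions: Ph3P=C(CH3)CHO (1.3 equiv), toluene, 80 °C
Reagents that add atoms: 2-(triphenyl-λ5-phosphanylidene)propanal, CC(C=O)=P(c1ccccc1)(c1ccccc1)c1ccccc1
Why: Wittig olefination with the stabilised formyl ylide is (E)-selective under thermodynamic control, reacts with the aliphatic aldehyde faster than with the less electrophilic enal product, and tolerates the free hydroxyl.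

Step 5
Reactants: 6 tert-butyl(but-3-yn-1-yloxy)dimethylsilane
Product: 8 methyl 5-[(tert-butyldimethylsilyl)oxy]pent-2-ynoate, via lithium acetylide 7 (not isolated)
Conditions: n-BuLi (1.05 equiv), THF, −78 °C; then ClCO2Me, −78 to 0 °C
Reagents that add atoms: methyl chloroformate, COC(=O)Cl
Why: Deprotonation of the terminal alkyne and C-acylation of the acetylide with the chloroformate (alkynoate synthesis).

Step 6
Reactants: 8 methyl 5-[(tert-butyldimethylsilyl)oxy]pent-2-ynoate
Product: 10 methyl (2Z)-5-[(tert-butyldimethylsilyl)oxy]-3-methylpent-2-enoate, via α-cuprio enoate 9 (not isolated)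
Conditions: Me2CuLi (1.2 equiv), THF, −78 °C; NH4Cl/MeOH at −78 °C
Reagents that add atoms: lithium dimethylcuprate, C[Cu-]C.[Li+]
Why: Syn carbocupration (conjugate addition of the cuprate to the ynoate) and protonation at −78 °C with retention place H cis to the new methyl, hence the chain cis to the ester [(2Z)], because the α-cuprio enoate keeps its geometry only in the cold.

Step 7
Reactants: 10 methyl (2Z)-5-[(tert-butyldimethylsilyl)oxy]-3-methylpent-2-enoate
Product: 11 methyl (2Z)-5-bromo-3-methylpent-2-enoate
Conditions: Ph3PBr2 (1.3 equiv), CH2Cl2, 0 °C to rt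
Reagents that add atoms: dibromotriphenylphosphorane, BrP(Br)(c1ccccc1)(c1ccccc1)c1ccccc1
Why: Ph3PBr2 converts the primary silyl ether directly into the bromide (O-phosphonium formation with loss of the silyl bromide, then SN2 by bromide), so the free (Z)-δ-hydroxy enoate, which would lactonise, never appears.

Step 8
Reactants: 12 prop-2-yn-1-ol
Product: 14 (2Z)-2-(iodomethylidene)but-3-en-1-ol, via cyclic alkenylmagnesium alkoxide 13 (not isolated)
Conditions: CH2=CHMgCl (3.2 equiv), CuI (10 mol %), THF, −10 °C to rt; then I2 (1.5 equiv), −60 to 0 °C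
Reagents that add atoms: vinylmagnesium chloride, C=C[Mg]Cl; iodine, II
Why: Alkoxide-directed anti-carbomagnesiation of the propargylic alcohol puts the vinyl group on C2 and magnesium on C3 cis to the CH2O group in a five-membered chelate, and iodinolysis with retention fixes iodine cis to CH2OH [(2Z)].

Step 9
Reactants: 11 methyl (2Z)-5-bromo-3-methylpent-2-enoate; 14 (2Z)-2-(iodomethylidene)but-3-en-1-ol
Product: 16 methyl (2Z,6Z)-7-(hydroxymethyl)-3-methylnona-2,6,8-trienoate, via alkylzinc bromide 15 (not isolated)
Conditions: 11 (1.6 equiv), Zn dust, LiCl, THF, 50 °C; then 14, Pd(OAc)2 (2 mol %), SPhos (4 mol %), THF, 25 °C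
Reagents that add atoms: none
Why: LiCl-mediated zinc insertion into the primary bromide and Negishi sp3–sp2 coupling with retention of the alkenyl iodide geometry; Pd/SPhos tolerates the ester and the free hydroxyl, so the chain ends cis to CH2OH, the outside position of the later diene.

Step 10
Reactants: 5 (2E,5R)-5-hydroxy-2,4,4-trimethylhepta-2,6-dienal; 16 methyl (2Z,6Z)-7-(hydroxymethyl)-3-methylnona-2,6,8-trienoate
Product: 18 di(propan-2-yl)silylene bis-ether (silaketal) linking the C5 oxygen of 5 to the CH2O oxygen of 16, via silyl triflate 17 (not isolated)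
Conditions: 5, i-Pr2Si(OTf)2 (1.0 equiv), 2,6-lutidine (3 equiv), CH2Cl2, −78 °C; then 16, −78 to 0 °C
Reagents that add atoms: di(propan-2-yl)silanediyl bis(trifluoromethanesulfonate), CC(C)[Si](OS(=O)(=O)C(F)(F)F)(OS(=O)(=O)C(F)(F)F)C(C)C
Why: Stepwise silyl ether formation with the bis-triflate: the hindered secondary alcohol of 5 takes up one silyl triflate at −78 °C and the primary allylic alcohol 16 then displaces the second triflate, which gives the unsymmetrical silaketal.

Step 11
Reactants: 18 silaketal of 5 and 16
Product: 19 silicon-bridged cycloadduct (ring B cyclohexene; C10 carries CH3 plus CHO; C5 is linked to C8 through C4–C3–O–Si(i-Pr)2–O–C17; configuration at C3 C5 C9 C10 as in 25)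
Conditions: Me2AlCl (2.5 equiv), CH2Cl2 (0.005 M), −78 to 0 °C; aq. potassium sodium tartrate
Reagents that add atoms: none
Why: Me2AlCl binds the formyl oxygen and the enal C5=C10 adds suprafacially to the tethered diene C6=C7–C8=C9 in a concerted but asynchronous intramolecular [4+2] cycloaddition in which the C5–C6 bond runs ahead of the C9–C10 bond; the closest known reaction type is the Lewis-acid-promoted type 2 intramolecular Diels–Alder reaction of 2-(oxymethyl)dienes held by a disposable silyl acetal tether. Ring B is closed as a cyclohexene by the cycloaddition itself, and the tether thereby becomes a ten-membered 1,4-bridge from C5 to C8 (bridged mode, with C7=C8 at the bridgehead as an (E)-cyclodecene unit). C5 and C10 are fixed by the (E)-geometry of the enal, which puts C4 and the C10 methyl on one face and C1 on the other (the later trans ring fusion), and C9 is fixed by the outside position of C11 on the diene together with the tether, which can span C4 to C17 only when C4 and the C10 methyl lie endo, so that C11 ends cis to the C10 methyl. The absolute sense follows from C3: in the folded tether its hydrogen must point at the diene and its vinyl group outward, and this exposes a single face of the enal. The step needs the regiochemistry C5 to C6 rather than C5 to C9, and this is secured because the β-carbon of the complexed enal, flanked by the quaternary C4, bonds first to the unsubstituted terminus C6 while the developing allyl cation is stabilised at C8 and C9 (ortho rule of the 1-substituted diene). It also needs chemoselectivity over the unactivated C3 vinyl group, which the low temperature secures.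

Step 12
Reactants: 19 silicon-bridged cycloadduct
Product: 20 silicon-bridged C10-vinyl cycloadduct (CHO of 19 converted into CH=CH2)
Conditions: Ph3PCH3Br (1.6 equiv), KN(SiMe3)2 (1.5 equiv), THF, 0 °C to rt
Reagents that add atoms: methyltriphenylphosphonium bromide, C[P+](c1ccccc1)(c1ccccc1)c1ccccc1.[Br-]
Why: Wittig methylenation of a non-enolisable neopentyl aldehyde; the ester and the silaketal are inert to the unstabilised ylide at 0 °C.

Step 13
Reactants: 20 silicon-bridged C10-vinyl cycloadduct
Product: 21 ring B triene diol (C10 vinyl; C3 vinyl carbinol; C17 hydroxymethyl on C8; configuration as in 25)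
Conditions: Bu4NF (3 equiv), AcOH (3 equiv), THF, 0 °C to rt
Reagents that add atoms: none
Why: Fluoride cleavage of both Si–O bonds (silyl ether deprotection), buffered with AcOH so that the ester and the (Z)-enoate are not exposed to basic fluoride.

Step 14
Reactants: 21 ring B triene diol
Product: 22 methyl (13Z)-3,17-dihydroxylabda-1,7,13-trien-15-oate (ent series; configuration as in 25)
Conditions: second-generation Grubbs catalyst RuCl2(=CHPh)(PCy3)(H2IMes) (5 mol %), CH2Cl2 (0.005 M), 40 °C
Reagents that add atoms: none
Why: Ring-closing metathesis of the two monosubstituted vinyl groups closes the six-membered ring A with loss of ethene (favoured by the gem-dimethyl and quaternary centres, C1 and C4 being trans-diequatorial on ring B), while the trisubstituted C7=C8 and C13=C14 bonds do not react with this catalyst.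

Step 15
Reactants: 22 methyl (13Z)-3,17-dihydroxylabda-1,7,13-trien-15-oate
Product: 23 methyl (13Z)-3,17-dihydroxylabda-7,13-dien-15-oate (ent series; configuration as in 25)
Conditions: 2-nitrobenzenesulfonylhydrazide (6 equiv), Et3N, CH2Cl2, rt
Reagents that add atoms: none
Why: Diimide reduction (concerted syn transfer of H2 from HN=NH) discriminates strongly by substitution, so the cis-disubstituted C1=C2 bond should be reduced while the trisubstituted C7=C8 and the conjugated C13=C14 bonds remain; no stereocentre is created.

Step 16
Reactants: 23 methyl (13Z)-3,17-dihydroxylabda-7,13-dien-15-oate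
Product: 24 methyl (13Z)-3-hydroxy-17-oxolabda-7,13-dien-15-oate (ent series; configuration as in 25)
Conditions: MnO2 (15 equiv), CH2Cl2, rt
Reagents that add atoms: none
Why: MnO2 oxidises only the allylic primary alcohol (C17) to the enal and leaves the saturated secondary C3 hydroxyl.

Step 17
Reactants: 24 methyl (13Z)-3-hydroxy-17-oxolabda-7,13-dien-15-oate
Product: 25 methyl (2Z)-5-[(1R,2S,4aS,6R,8aS)-2-formyl-6-hydroxy-5,5,8a-trimethyldecahydronaphthalen-1-yl]-3-methylpent-2-enoate (target)
Conditions: Hantzsch ester (1.3 equiv), dibenzylammonium trifluoroacetate (20 mol %), THF, 45 °C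
Reagents that add atoms: none
Why: Organocatalytic transfer hydrogenation (iminium activation, hydride transfer from the Hantzsch ester to C7) reduces only the enal and not the β,β-disubstituted enoate, and C8 is set under thermodynamic control by enamine/iminium equilibration to the equatorial formyl group trans to the C9 chain, because an axial formyl group would be 1,3-diaxial to the C10 methyl.

**Compound list**
1 | (S)-pantolactone, (3S)-3-hydroxy-4,4-dimethyloxolan-2-one | CC1(C)COC(=O)[C@H]1O | starting material
2 | (3S)-4,4-dimethyloxolane-2,3-diol (lactol, both anomers) | CC1(C)COC(O)[C@H]1O | intermediate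
3 | (3R)-2,2-dimethylpent-4-ene-1,3-diol | OCC(C)(C)[C@H](O)C=C | intermediate
4 | (3R)-3-hydroxy-2,2-dimethylpent-4-enal | O=CC(C)(C)[C@H](O)C=C | intermediate
5 | (2E,5R)-5-hydroxy-2,4,4-trimethylhepta-2,6-dienal | O=C/C(C)=C/C(C)(C)[C@H](O)C=C | intermediate
6 | tert-butyl(but-3-yn-1-yloxy)dimethylsilane | C#CCCO[Si](C)(C)C(C)(C)C | starting material
7 | lithium acetylide of 6 | [Li]C#CCCO[Si](C)(C)C(C)(C)C | intermediate
8 | methyl 5-[(tert-butyldimethylsilyl)oxy]pent-2-ynoate | COC(=O)C#CCCO[Si](C)(C)C(C)(C)C | intermediate
9 | α-cuprio enoate, lithium alkenyl(methyl)cuprate from 8 (Cu cis to the new methyl) | COC(=O)/C([Cu-]C)=C(/C)CCO[Si](C)(C)C(C)(C)C.[Li+] | intermediate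
10 | methyl (2Z)-5-[(tert-butyldimethylsilyl)oxy]-3-methylpent-2-enoate | COC(=O)/C=C(/C)CCO[Si](C)(C)C(C)(C)C | intermediate
11 | methyl (2Z)-5-bromo-3-methylpent-2-enoate | COC(=O)/C=C(/C)CCBr | intermediate
12 | prop-2-yn-1-ol | C#CCO | starting material
13 | cyclic alkenylmagnesium alkoxide, 3-ethenyl-2,5-dihydro-1,2-oxamagnesole | C=CC1=C[Mg]OC1 | intermediate
14 | (2Z)-2-(iodomethylidene)but-3-en-1-ol | OC/C(C=C)=C\I | intermediate
15 | [(3Z)-5-methoxy-3-methyl-5-oxopent-3-en-1-yl]zinc bromide | COC(=O)/C=C(/C)CC[Zn]Br | intermediate
16 | methyl (2Z,6Z)-7-(hydroxymethyl)-3-methylnona-2,6,8-trienoate | COC(=O)/C=C(/C)CC/C=C(/C=C)CO | intermediate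
17 | silyl triflate: 5 bound through its C5 oxygen to Si(i-Pr)2OTf | O=C/C(C)=C/C(C)(C)[C@H](O[Si](C(C)C)(C(C)C)OS(=O)(=O)C(F)(F)F)C=C | intermediate
18 | silaketal: i-Pr2Si bis-ether of the C5 oxygen of 5 and the CH2O oxygen of 16 | O=C/C(C)=C/C(C)(C)[C@H](O[Si](C(C)C)(C(C)C)OC/C(C=C)=C\CC/C(C)=C\C(=O)OC)C=C | intermediate
19 | silicon-bridged cycloadduct: ring B cyclohexene (C7=C8), C10 with CH3 and CHO, C9 with the (3Z)-5-methoxy-3-methyl-5-oxopent-3-enyl chain, C5 linked to C8 through C4(CH3)2–C3H(CH=CH2)–O–Si(i-Pr)2–O–C17H2; C3, C5, C9, C10 as in 25 | COC(=O)/C=C(/C)CC[C@@H]1C2=CC[C@H](C(C)(C)[C@@H](C=C)O[Si](C(C)C)(C(C)C)OC2)[C@@]1(C)C=O | intermediate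
20 | silicon-bridged C10-vinyl cycloadduct (as 19, CHO replaced by CH=CH2) | COC(=O)/C=C(/C)CC[C@@H]1C2=CC[C@H](C(C)(C)[C@@H](C=C)O[Si](C(C)C)(C(C)C)OC2)[C@@]1(C)C=C | intermediate
21 | ring B triene diol: C10 vinyl, C3 vinyl carbinol, C8 hydroxymethyl; C3, C5, C9, C10 as in 25 | COC(=O)/C=C(/C)CC[C@@H]1C(CO)=CC[C@H](C(C)(C)[C@@H](C=C)O)[C@@]1(C)C=C | intermediate
22 | methyl (13Z)-3,17-dihydroxylabda-1,7,13-trien-15-oate, ent series, configuration as in 25 | COC(=O)/C=C(/C)CC[C@@H]1C(CO)=CC[C@@H]2C(C)(C)[C@H](O)C=C[C@@]12C | intermediate
23 | methyl (13Z)-3,17-dihydroxylabda-7,13-dien-15-oate, ent series, configuration as in 25 | COC(=O)/C=C(/C)CC[C@@H]1C(CO)=CC[C@@H]2C(C)(C)[C@H](O)CC[C@@]12C | intermediate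
24 | methyl (13Z)-3-hydroxy-17-oxolabda-7,13-dien-15-oate, ent series, configuration as in 25 | COC(=O)/C=C(/C)CC[C@@H]1C(C=O)=CC[C@@H]2C(C)(C)[C@H](O)CC[C@@]12C | intermediate
25 | methyl (2Z)-5-[(1R,2S,4aS,6R,8aS)-2-formyl-6-hydroxy-5,5,8a-trimethyldecahydronaphthalen-1-yl]-3-methylpent-2-enoate | COC(=O)/C=C(/C)CC[C@@H]1[C@@H](C=O)CC[C@@H]2C(C)(C)[C@H](O)CC[C@@]12C | target

**Totals**
Total step count: 17.
Longest linear sequence: 12 steps (steps 1–4 and 10–17).

**Three steps most likely to fail**

Step 11 (key step). The cycloaddition may take the 1,3-bridged course (C5 bonding to C9), may stall because the quaternary C4 has to sit endo above the diene, or the Lewis acid may cleave the silaketal before the cycloaddition. The fallback is an untethered, pressure-promoted bimolecular Diels–Alder reaction; it sets out from 5 and 16 and comes back at 21. Compound 5 is silylated (Et3SiCl, imidazole) to (2E,5R)-2,4,4-trimethyl-5-[(triethylsilyl)oxy]hepta-2,6-dienal F1, and 16 (t-BuMe2SiCl, imidazole) to methyl (2Z,6Z)-7-{[(tert-butyldimethylsilyl)oxy]methyl}-3-methylnona-2,6,8-trienoate F2. The two are combined without Lewis acid at 12–15 kbar in CH2Cl2 at room temperature. The ortho rule should still join C5 to C6 and C10 to C9, but the endo/exo and facial control of the tether is lost, so the exo-formyl isomer with the configuration of 19, the bis-silyl ether cycloadduct F3, would have to be separated from its isomers. Wittig methylenation as in step 12 should give the C10-vinyl bis-silyl ether F4, and Bu4NF/AcOH should remove both silyl groups to give 21.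

Step 15. Diimide transfer to the hindered C1=C2 bond may be slow, and forcing it may reduce part of the C7=C8 or C13=C14 bonds. The fallback is a hydroxyl-directed hydrogenation; it sets out from 22 and comes back at 23. t-BuMe2SiCl/imidazole should silylate the primary allylic hydroxyl selectively to the C17 tert-butyldimethylsilyl ether of 22 F5. H2 (1 atm) with [Ir(cod)(PCy3)(py)]PF6 in CH2Cl2 should then be delivered by the free C3 hydroxyl to the neighbouring C1=C2 bond, giving the 1,2-dihydro C17 silyl ether F6. Bu4NF should return 23.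

Step 17. Iminium formation at the hindered, α-branched enal may be slow, and deconjugation through the dienamine may compete with hydride transfer. The fallback is a transition-metal-catalysed redox isomerisation of the allylic alcohol; it sets out from 23 (step 16 is then not run) and comes back at 25. [Ir(cod)(PCy3)(py)]PF6, activated with H2 and then degassed (THF, rt), should move the C7=C8 bond to the enol by a 1,3-hydride shift and so give the aldehyde directly; brief treatment with DBU should equilibrate C8 to the equatorial formyl group. This fallback makes no new compound (entry F0).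

**Further compounds**
F1 | step 11 | (2E,5R)-2,4,4-trimethyl-5-[(triethylsilyl)oxy]hepta-2,6-dienal | O=C/C(C)=C/C(C)(C)[C@H](O[Si](CC)(CC)CC)C=C
F2 | step 11 | methyl (2Z,6Z)-7-{[(tert-butyldimethylsilyl)oxy]methyl}-3-methylnona-2,6,8-trienoate | COC(=O)/C=C(/C)CC/C=C(/C=C)CO[Si](C)(C)C(C)(C)C
F3 | step 11 | bis-silyl ether cycloadduct (untethered analogue of 19: C17 OSi(t-Bu)Me2, C3 OSiEt3, C10 CHO) | COC(=O)/C=C(/C)CC[C@@H]1C(CO[Si](C)(C)C(C)(C)C)=CC[C@H](C(C)(C)[C@@H](C=C)O[Si](CC)(CC)CC)[C@@]1(C)C=O
F4 | step 11 | C10-vinyl bis-silyl ether (bis-silyl ether of 21) | COC(=O)/C=C(/C)CC[C@@H]1C(CO[Si](C)(C)C(C)(C)C)=CC[C@H](C(C)(C)[C@@H](C=C)O[Si](CC)(CC)CC)[C@@]1(C)C=C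
F5 | step 15 | C17 tert-butyldimethylsilyl ether of 22 | COC(=O)/C=C(/C)CC[C@@H]1C(CO[Si](C)(C)C(C)(C)C)=CC[C@@H]2C(C)(C)[C@H](O)C=C[C@@]12C
F6 | step 15 | C17 tert-butyldimethylsilyl ether of 23 | COC(=O)/C=C(/C)CC[C@@H]1C(CO[Si](C)(C)C(C)(C)C)=CC[C@@H]2C(C)(C)[C@H](O)CC[C@@]12C
F0 | step 17 | none | none
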